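**Plan**

1. Ring A is the formyl- and methyl-bearing arene; ring B is the hexasubstituted arene. Retrosynthetic cuts, in order: the lactol configuration, the benzylic acetate, the acetals masking the hydroxyphthalide, the ring A formyl carbon (back to C–I), the aromaticity of ring A, the iodide, the ring A C–O bond of the diaryl ether (key), the depside ester C–O bond, and the two C–C bonds of a Michael–Claisen annulation.
2. Enabling feature: the ether-bearing carbon of ring A sits next to the carbon that carries the lactone carbonyl. One oxidation level down it is a ketone of a cyclohexane-1,3-dione β-keto ester, seven atoms away from the ring B phenol oxygen through the ester. Ring B has no free CH.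
3. Forward: the ring A carbocycle is made first. Ring B is built from methyl 2,4-dihydroxy-3-methylbenzoate (benzylic oxidation, benzodioxine acetonide ring, hydroxylation, formylation). The two are joined as an aryl β-keto ester through an acylketene.
4. The seven-membered ring then closes by acid-catalysed enol etherification. The enol ether is iodinated at the CH between its two oxygenated carbons, ring A is aromatized, the iodide is carbonylated, and aqueous acid closes the lactol ring before acetolysis of the benzylic alcohol.
5. Stereochemistry: the lactol carbon is the only stereocentre of the target and is labile in solution; it is set as (S) in the last step by seeded crystallization. The racemic trans centres of the dihydro ring are erased on aromatization.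

Key step: step 15

Remark: the lactol carbon epimerizes in solution by ring-chain tautomerism, so the (S) form can only be held in the crystal; it is assumed that the target crystallizes as a conglomerate, so that seeding decides the handedness.

**Route**

Step 1
Reactants: 1 tert-butyl acetoacetate; 2 ethyl (E)-but-2-enoate (ethyl crotonate)
Product: 4 tert-butyl trans-6-methyl-2,4-dioxocyclohexane-1-carboxylate (racemate), via Michael adduct 3 (not isolated)
Conditions: t-BuOK, t-BuOH, reflux; then aq. HCl
Reagents that add atoms: none
Why: Michael addition of the acetoacetate enolate to the crotonate and Dieckmann-type Claisen closure of the acetyl methyl group onto the ethyl ester should give the dihydroorsellinate ring with the tert-butyl ester intact; the trans relation of methyl and ester is the thermodynamic one at the epimerizable ester-bearing carbon.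

Step 2
Reactants: 5 methyl 2,4-dihydroxy-3-methylbenzoate
Product: 6 methyl 2,4-diacetoxy-3-methylbenzoate
Conditions: Ac2O, pyridine, DMAP (cat.), rt
Reagents that add atoms: acetic anhydride, CC(=O)OC(C)=O
Why: DMAP-catalysed O-acetylation of both phenols, the chelated one included, deactivates the ring so that the radical step that follows meets only the benzylic methyl group.

Step 3
Reactants: 6 methyl 2,4-diacetoxy-3-methylbenzoate
Product: 7 methyl 2,4-diacetoxy-3-(bromomethyl)benzoate
Conditions: NBS, AIBN (cat.), PhCF3, reflux
Reagents that add atoms: N-bromosuccinimide, O=C1CCC(=O)N1Br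
Why: Wohl–Ziegler bromination at the only benzylic position; the acylated ring is too electron-poor for nuclear bromination.

Step 4
Reactants: 7 methyl 2,4-diacetoxy-3-(bromomethyl)benzoate
Product: 8 methyl 2,4-dihydroxy-3-(hydroxymethyl)benzoate
Conditions: NaOH, THF/H2O, 0 °C, high dilution; then HCl to pH 4
Reagents that add atoms: water (as hydroxide), O
Why: saponification of the two aryl acetates and hydrolysis of the activated benzylic bromide should give the salicyl alcohol, while the methyl ester, a chelated salicylate, resists cold dilute base.

Step 5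
Reactants: 8 methyl 2,4-dihydroxy-3-(hydroxymethyl)benzoate
Product: 9 methyl 4-(benzyloxy)-2-hydroxy-3-(hydroxymethyl)benzoate
Conditions: BnBr, K2CO3, acetone, 40 °C
Reagents that add atoms: benzyl bromide, BrCc1ccccc1
Why: Williamson etherification at the 4-hydroxyl, the most acidic phenol (para to the ester) and the only one not hydrogen-bonded to the ester; the chelated phenol and the alcohol stay free.

Step 6
Reactants: 9 methyl 4-(benzyloxy)-2-hydroxy-3-(hydroxymethyl)benzoate
Product: 10 methyl 5-(benzyloxy)-2,2-dimethyl-4H-1,3-benzodioxine-8-carboxylate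
Conditions: 2,2-dimethoxypropane, PPTS (cat.), acetone, rt
Reagents that add atoms: 2,2-dimethoxypropane, COC(C)(C)OC
Why: acid-catalysed transketalization closes the isopropylidene acetal of the salicyl alcohol; with the other flanking oxygen benzylated, only the phenol next to the ester can take part, and this is the oxygen that must stay alkylated to block quinone methide formation later.

Step 7
Reactants: 10 methyl 5-(benzyloxy)-2,2-dimethyl-4H-1,3-benzodioxine-8-carboxylate
Product: 11 methyl 5-(benzyloxy)-6-bromo-2,2-dimethyl-4H-1,3-benzodioxine-8-carboxylate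
Conditions: NBS, MeCN, 0 °C to rt, dark
Reagents that add atoms: N-bromosuccinimide, O=C1CCC(=O)N1Br
Why: electrophilic aromatic bromination should go to C6, ortho to the benzyloxy group and para to the acetal oxygen, since C7 is meta to both oxygens and ortho to the ester.

Step 8
Reactants: 11 methyl 5-(benzyloxy)-6-bromo-2,2-dimethyl-4H-1,3-benzodioxine-8-carboxylate
Product: 13 methyl 5-(benzyloxy)-6-hydroxy-2,2-dimethyl-4H-1,3-benzodioxine-8-carboxylate, via pinacol boronate 12 (not isolated)
Conditions: B2pin2, PdCl2(dppf) (cat.), KOAc, dioxane, 90 °C; then H2O2, NaOH, THF/H2O, 0 °C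
Reagents that add atoms: hydrogen peroxide, OO (the phenol oxygen); bis(pinacolato)diboron, CC1(C)OB(OC1(C)C)B1OC(C)(C)C(C)(C)O1 (boron of 12 only)
Why: Miyaura borylation of the aryl bromide followed by oxidative ipso-hydroxylation of the boronate places the second catechol oxygen exactly where the bromine stood.

Step 9
Reactants: 13 methyl 5-(benzyloxy)-6-hydroxy-2,2-dimethyl-4H-1,3-benzodioxine-8-carboxylate
Product: 14 methyl 5-(benzyloxy)-7-formyl-6-hydroxy-2,2-dimethyl-4H-1,3-benzodioxine-8-carboxylate
Conditions: MgCl2, Et3N, (CH2O)n, MeCN, reflux; then aq. HCl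
Reagents that add atoms: paraformaldehyde (formaldehyde), C=O
Why: Casnati–Skattebøl ortho-formylation, in which the magnesium phenoxide delivers formaldehyde to the ortho carbon and a second formaldehyde takes up hydride; C7 is the only free ring position and the non-acidic medium spares the acetonide and the benzyl ether.

Step 10
Reactants: 14 methyl 5-(benzyloxy)-7-formyl-6-hydroxy-2,2-dimethyl-4H-1,3-benzodioxine-8-carboxylate
Product: 15 methyl 5-(benzyloxy)-6-[(tert-butyldimethylsilyl)oxy]-7-formyl-2,2-dimethyl-4H-1,3-benzodioxine-8-carboxylate
Conditions: TBSCl, imidazole, DMF, rt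
Reagents that add atoms: tert-butyldimethylsilyl chloride, CC(C)(C)[Si](C)(C)Cl
Why: imidazole-mediated silylation masks the future ether oxygen with a group that survives hydrogenolysis and heat and is later removed by fluoride without base.

Step 11
Reactants: 15 methyl 5-(benzyloxy)-6-[(tert-butyldimethylsilyl)oxy]-7-formyl-2,2-dimethyl-4H-1,3-benzodioxine-8-carboxylate
Product: 16 methyl 5-(benzyloxy)-6-[(tert-butyldimethylsilyl)oxy]-7-(1,3-dioxolan-2-yl)-2,2-dimethyl-4H-1,3-benzodioxine-8-carboxylate
Conditions: (TMSOCH2)2, TMSOTf (cat.), CH2Cl2, -78 to -20 °C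
Reagents that add atoms: 1,2-bis(trimethylsilyloxy)ethane, C[Si](C)(C)OCCO[Si](C)(C)C
Why: Noyori acetalization turns the hindered aldehyde into its dioxolane under aprotic low-temperature conditions that leave the acetonide, silyl ether and esters alone; the aldehyde must be masked before it meets the 1,3-dione.

Step 12
Reactants: 16 methyl 5-(benzyloxy)-6-[(tert-butyldimethylsilyl)oxy]-7-(1,3-dioxolan-2-yl)-2,2-dimethyl-4H-1,3-benzodioxine-8-carboxylate
Product: 17 methyl 6-[(tert-butyldimethylsilyl)oxy]-7-(1,3-dioxolan-2-yl)-5-hydroxy-2,2-dimethyl-4H-1,3-benzodioxine-8-carboxylate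
Conditions: H2 (1 atm), Pd/C, EtOAc, rt
Reagents that add atoms: none
Why: neutral hydrogenolysis of the benzyl aryl ether frees only the phenol meant for the depside ester, with no base present that could move the silyl group.

Step 13
Reactants: 17 methyl 6-[(tert-butyldimethylsilyl)oxy]-7-(1,3-dioxolan-2-yl)-5-hydroxy-2,2-dimethyl-4H-1,3-benzodioxine-8-carboxylate; 4 tert-butyl trans-6-methyl-2,4-dioxocyclohexane-1-carboxylate
Product: 19 6-[(tert-butyldimethylsilyl)oxy]-7-(1,3-dioxolan-2-yl)-8-(methoxycarbonyl)-2,2-dimethyl-4H-1,3-benzodioxin-5-yl trans-6-methyl-2,4-dioxocyclohexane-1-carboxylate (racemate), via acylketene 18 (not isolated)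
Conditions: 4 (2 equiv), toluene, 110 °C, N2 sweep to remove t-BuOH
Reagents that add atoms: none
Why: thermal transesterification of a tert-butyl β-keto ester, which loses tert-butanol to an acylketene that the single free phenol captures under neutral conditions (the free β-keto acid would decarboxylate); the thermodynamic trans relation in ring A is kept.

Step 14
Reactants: 19 the silyl-protected aryl β-keto ester
Product: 20 7-(1,3-dioxolan-2-yl)-6-hydroxy-8-(methoxycarbonyl)-2,2-dimethyl-4H-1,3-benzodioxin-5-yl trans-6-methyl-2,4-dioxocyclohexane-1-carboxylate (racemate; ring B catechol monoester of trans-dihydroorsellinic acid)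
Conditions: HF·pyridine, THF, 0 °C
Reagents that add atoms: none
Why: fluoride-mediated desilylation in a weakly acidic medium releases the ring B phenol without forming the phenoxide that would trigger acyl transfer between the catechol oxygens.

Step 15
Reactants: 20 the ring B catechol monoester of trans-dihydroorsellinic acid
Product: 21 seven-membered vinylogous ester lactone (racemate): ring A is a 5-methylcyclohex-2-en-1-one whose C3 carries the ring B aryloxy oxygen as enol ether and whose C4 carries the lactone carbonyl (4,5-trans); ring B keeps the methyl ester, dioxolane and acetonide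
Conditions: TsOH (10 mol%), benzene, reflux through 4 Å molecular sieves, 0.003 M
Reagents that add atoms: none
Why: Proposed new method: TsOH protonates the enolized 1,3-dione to a delocalized hydroxyallyl cation, the ring B phenol adds to the carbon next to the ester-bearing carbon, and loss of water (taken up by the sieves) leaves the conjugated aryl vinylogous ester. The closest known reactions are the acid-catalysed enol etherification of cyclic 1,3-diones with alcohols under azeotropic water removal and the O-attack of a phenol on a β-keto carbonyl in the Simonis chromone synthesis. The seven-membered ring closes in a 7-exo-trig mode; no new stereocentre arises, and the racemic trans pair of ring A is carried on unchanged until step 17 erases it. Site selectivity between the two ketone carbons comes from the ester tether, since the remote carbonyl could only be reached through a nine-membered ring, and C-alkylation of the arene (Pechmann or Friedel–Crafts type) is excluded because ring B has no free CH. The selectivity to be watched is retention of the acyl group on its own catechol oxygen: acid activates the weakly basic aryl ester far less than the vinylogous acid, the temperature is held at 80 °C to limit acylketene extrusion, and high dilution suppresses intermolecular enol ether formation. The dioxolane keeps the ring B aldehyde from Knoevenagel condensation with the dione, and the acetonide blocks ionization at the benzylic carbon.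

Step 16
Reactants: 21 the vinylogous ester lactone
Product: 22 2-iodo derivative of 21 (iodine on the enone carbon between the aryloxy-bearing carbon and the ketone; racemate)
Conditions: NIS, CH2Cl2, 0 °C to rt, dark
Reagents that add atoms: N-iodosuccinimide, O=C1CCC(=O)N1I
Why: electrophilic α-iodination of a vinylogous ester; this CH is the only nucleophilic alkene carbon in the molecule, so the halogen marks, before aromatization, the position that will lie between the two ring A oxygens.

Step 17
Reactants: 22 the iodo vinylogous ester
Product: 23 aromatized iodophenol depsidone: ring A carries, going round from the lactone carbonyl carbon, methyl, H, hydroxyl, iodine and the ether oxygen; ring B unchanged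
Conditions: DDQ, 1,4-dioxane, 70 °C
Reagents that add atoms: none
Why: DDQ dehydrogenation of a cyclohexane-1,3-dione enol ether to the resorcinol monoether, eased by the acidic hydrogen at the ester-bearing carbon; the electron-poor, fully substituted ring B and its acetals should not be oxidized, and both ring A stereocentres disappear.

Step 18
Reactants: 23 the iodophenol depsidone
Product: 24 formyl depsidone: as 23 with CHO in place of iodine
Conditions: CO (1 atm), Bu3SnH (slow addition), Pd(PPh3)4 (cat.), toluene, 50 °C
Reagents that add atoms: carbon monoxide, [C-]#[O+]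
Why: palladium-catalysed reductive carbonylation (formylation) of the aryl iodide under neutral conditions puts the formyl group on the carbon between the two oxygens, a site that direct formylation of the phenol would not favour over the one next to the methyl group.

Step 19
Reactants: 24 the formyl depsidone
Product: 26 salazinic acid (lactol carbon racemic), via formyl methyl ester 25 (not isolated)
Conditions: 2 M HCl, THF, 45 °C
Reagents that add atoms: water, O
Why: acid hydrolysis removes the acetonide and the dioxolane, and the freed aldehyde, as its hydrate, attacks the neighbouring methyl ester (neighbouring-group-assisted lactonization to the pseudo-acid) to close the hydroxyphthalide; the depsidone aryl ester and the ring A salicylaldehyde should tolerate aqueous acid.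

Step 20
Reactants: 26 salazinic acid
Product: 27 galbinic acid with the lactol carbon racemic
Conditions: AcOH, 100 °C
Reagents that add atoms: acetic acid, CC(=O)O
Why: solvolytic acetolysis (SN1-type substitution) of the benzylic alcohol, which ionizes easily because of the ortho-hydroxyl group; phenols and the lactol hydroxyl are not esterified by acetic acid alone.

Step 21
Reactants: 27 galbinic acid with the lactol carbon racemic
Product: 28 (S)-galbinic acid
Conditions: acetone/AcOH (trace), seed crystals of 28, slow cooling (40 to 5 °C) with stirring
Reagents that add atoms: none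
Why: crystallization-induced asymmetric transformation: the lactol carbon racemizes in solution through ring-chain tautomerism to the formyl acid while crystals of the seeded (S) form grow, so the stereocentre is set by the seed and held by the lattice (seed from a first small resolution on a chiral phase).

**Compound list**

1 | tert-butyl acetoacetate | CC(=O)CC(=O)OC(C)(C)C | starting material
2 | ethyl (E)-but-2-enoate | C/C=C/C(=O)OCC | starting material
3 | 1-tert-butyl 5-ethyl 2-acetyl-3-methylpentanedioate (Michael adduct, diastereomer mixture) | CCOC(=O)CC(C)C(C(C)=O)C(=O)OC(C)(C)C | intermediate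
4 | tert-butyl trans-6-methyl-2,4-dioxocyclohexane-1-carboxylate (racemate, one enantiomer drawn) | C[C@@H]1CC(=O)CC(=O)[C@H]1C(=O)OC(C)(C)C | intermediate
5 | methyl 2,4-dihydroxy-3-methylbenzoate | COC(=O)c1ccc(O)c(C)c1O | starting material
6 | methyl 2,4-diacetoxy-3-methylbenzoate | COC(=O)c1ccc(OC(C)=O)c(C)c1OC(C)=O | intermediate
7 | methyl 2,4-diacetoxy-3-(bromomethyl)benzoate | COC(=O)c1ccc(OC(C)=O)c(CBr)c1OC(C)=O | intermediate
8 | methyl 2,4-dihydroxy-3-(hydroxymethyl)benzoate | COC(=O)c1ccc(O)c(CO)c1O | intermediate
9 | methyl 4-(benzyloxy)-2-hydroxy-3-(hydroxymethyl)benzoate | COC(=O)c1ccc(OCc2ccccc2)c(CO)c1O | intermediate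
10 | methyl 5-(benzyloxy)-2,2-dimethyl-4H-1,3-benzodioxine-8-carboxylate | COC(=O)c1ccc(OCc2ccccc2)c2COC(C)(C)Oc12 | intermediate
11 | methyl 5-(benzyloxy)-6-bromo-2,2-dimethyl-4H-1,3-benzodioxine-8-carboxylate | COC(=O)c1cc(Br)c(OCc2ccccc2)c2COC(C)(C)Oc12 | intermediate
12 | methyl 5-(benzyloxy)-2,2-dimethyl-6-(4,4,5,5-tetramethyl-1,3,2-dioxaborolan-2-yl)-4H-1,3-benzodioxine-8-carboxylate | COC(=O)c1cc(B2OC(C)(C)C(C)(C)O2)c(OCc2ccccc2)c2COC(C)(C)Oc12 | intermediate
13 | methyl 5-(benzyloxy)-6-hydroxy-2,2-dimethyl-4H-1,3-benzodioxine-8-carboxylate | COC(=O)c1cc(O)c(OCc2ccccc2)c2COC(C)(C)Oc12 | intermediate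
14 | methyl 5-(benzyloxy)-7-formyl-6-hydroxy-2,2-dimethyl-4H-1,3-benzodioxine-8-carboxylate | COC(=O)c1c(C=O)c(O)c(OCc2ccccc2)c2COC(C)(C)Oc12 | intermediate
15 | methyl 5-(benzyloxy)-6-[(tert-butyldimethylsilyl)oxy]-7-formyl-2,2-dimethyl-4H-1,3-benzodioxine-8-carboxylate | COC(=O)c1c(C=O)c(O[Si](C)(C)C(C)(C)C)c(OCc2ccccc2)c2COC(C)(C)Oc12 | intermediate
16 | methyl 5-(benzyloxy)-6-[(tert-butyldimethylsilyl)oxy]-7-(1,3-dioxolan-2-yl)-2,2-dimethyl-4H-1,3-benzodioxine-8-carboxylate | COC(=O)c1c(C2OCCO2)c(O[Si](C)(C)C(C)(C)C)c(OCc2ccccc2)c2COC(C)(C)Oc12 | intermediate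
17 | methyl 6-[(tert-butyldimethylsilyl)oxy]-7-(1,3-dioxolan-2-yl)-5-hydroxy-2,2-dimethyl-4H-1,3-benzodioxine-8-carboxylate | COC(=O)c1c(C2OCCO2)c(O[Si](C)(C)C(C)(C)C)c(O)c2COC(C)(C)Oc12 | intermediate
18 | 5-methyl-6-(oxomethylidene)cyclohexane-1,3-dione (acylketene; racemate, one enantiomer drawn) | C[C@@H]1CC(=O)CC(=O)C1=C=O | intermediate
19 | 6-[(tert-butyldimethylsilyl)oxy]-7-(1,3-dioxolan-2-yl)-8-(methoxycarbonyl)-2,2-dimethyl-4H-1,3-benzodioxin-5-yl trans-6-methyl-2,4-dioxocyclohexane-1-carboxylate (racemate, one enantiomer drawn) | C[C@@H]1CC(=O)CC(=O)[C@H]1C(=O)Oc1c(O[Si](C)(C)C(C)(C)C)c(C2OCCO2)c(C(=O)OC)c2OC(C)(C)OCc12 | intermediate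
20 | 7-(1,3-dioxolan-2-yl)-6-hydroxy-8-(methoxycarbonyl)-2,2-dimethyl-4H-1,3-benzodioxin-5-yl trans-6-methyl-2,4-dioxocyclohexane-1-carboxylate (key-step precursor; racemate, one enantiomer drawn) | C[C@@H]1CC(=O)CC(=O)[C@H]1C(=O)Oc1c(O)c(C2OCCO2)c(C(=O)OC)c2OC(C)(C)OCc12 | intermediate
21 | seven-membered vinylogous ester lactone: 3-aryloxy-5-methylcyclohex-2-en-1-one bridged from C4 by the lactone carbonyl to ring B, which bears methyl ester, dioxolane and acetonide (key-step product; 4,5-trans racemate, one enantiomer drawn) | C[C@@H]1CC(=O)C=C2Oc3c(C4OCCO4)c(C(=O)OC)c4OC(C)(C)OCc4c3OC(=O)[C@@H]12 | intermediate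
22 | 2-iodo derivative of 21 (racemate, one enantiomer drawn) | C[C@@H]1CC(=O)C(I)=C2Oc3c(C4OCCO4)c(C(=O)OC)c4OC(C)(C)OCc4c3OC(=O)[C@@H]12 | intermediate
23 | iodophenol depsidone (ring A: methyl, H, OH, I, ether O; ring B: methyl ester, dioxolane, acetonide) | Cc1cc(O)c(I)c2Oc3c(C4OCCO4)c(C(=O)OC)c4OC(C)(C)OCc4c3OC(=O)c12 | intermediate
24 | formyl depsidone (as 23, CHO for I) | Cc1cc(O)c(C=O)c2Oc3c(C4OCCO4)c(C(=O)OC)c4OC(C)(C)OCc4c3OC(=O)c12 | intermediate
25 | depsidone with ring B carrying free CHO, CO2Me, OH and CH2OH (formyl methyl ester) | Cc1cc(O)c(C=O)c2Oc3c(C=O)c(C(=O)OC)c(O)c(CO)c3OC(=O)c12 | intermediate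
26 | salazinic acid (lactol carbon racemic) | Cc1cc(O)c(C=O)c2Oc3c4C(O)OC(=O)c4c(O)c(CO)c3OC(=O)c12 | intermediate
27 | galbinic acid, lactol carbon racemic | CC(=O)OCc1c(O)c2c(c3c1OC(=O)c1c(C)cc(O)c(C=O)c1O3)C(O)OC2=O | intermediate
28 | (S)-galbinic acid | CC(=O)OCc1c(O)c2c(c3c1OC(=O)c1c(C)cc(O)c(C=O)c1O3)[C@@H](O)OC2=O | target

**Step count**

Total: 21 steps. Longest linear sequence: 20 steps (steps 2 to 21, from 5); step 1 is a one-step side branch that supplies 4.

**Steps most likely to fail**

Step 15. The acyl group may shift to the neighbouring phenol oxygen, or leave as the acylketene, before the phenol condenses with the ketone; or the weakly nucleophilic phenol may not condense at all against the reverse hydrolysis. The fallback takes the ether oxygen from the dione instead of from ring B, so no free catechol hydroxyl ever exists. It sets out from 11 and 4 and comes back at 21. Ester-directed magnesiation of 11 with TMPMgCl·LiCl (THF, -20 °C) and a DMF quench should give methyl 5-(benzyloxy)-6-bromo-7-formyl-2,2-dimethyl-4H-1,3-benzodioxine-8-carboxylate F1. Acetalization as in step 11 gives methyl 5-(benzyloxy)-6-bromo-7-(1,3-dioxolan-2-yl)-2,2-dimethyl-4H-1,3-benzodioxine-8-carboxylate F2. Brief base-free hydrogenolysis (H2, Pd/C, EtOAc), in which a benzyl aryl ether should go before a hindered aryl bromide, gives methyl 6-bromo-7-(1,3-dioxolan-2-yl)-5-hydroxy-2,2-dimethyl-4H-1,3-benzodioxine-8-carboxylate F3. Acylation with 4 as in step 13 gives 6-bromo-7-(1,3-dioxolan-2-yl)-8-(methoxycarbonyl)-2,2-dimethyl-4H-1,3-benzodioxin-5-yl trans-6-methyl-2,4-dioxocyclohexane-1-carboxylate F4. Copper-catalysed Ullmann-type O-arylation of the dione enolate (CuI, 1,10-phenanthroline, Cs2CO3, dioxane, 90 °C), a known route to aryl enol ethers of 1,3-dicarbonyl compounds, then closes the same seven-membered ring to 21; only the enolate oxygen on the carbon next to the ester-bearing carbon can reach the bromide.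

Step 21. The racemate may crystallize as a racemic compound and not as a conglomerate, so that seeding cannot steer the solid to one hand. The fallback sets out from 27 and comes back at 28. 27 would be resolved by preparative chromatography on a chiral stationary phase (immobilized polysaccharide phase, hexane/EtOAc with a trace of AcOH, -20 °C), conditions under which lactols of this kind racemize slowly. The (S) fraction would be concentrated cold and crystallized at once; the other fraction would be left at room temperature to racemize and recycled. No new compound is made (F0).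

Step 13. Capture of the acylketene by the doubly ortho-substituted phenol may be slower than ketene self-reaction and O-acylation of the dione enol, and long heating may let the silyl group move to the free phenol. The fallback replaces thermal ketene generation by thiophile-promoted acyl transfer at room temperature. It sets out from 2 and 17 and comes back at 19. Commercial S-tert-butyl 3-oxobutanethioate F5 is annulated with 2 as in step 1 (t-BuOK, THF) to S-tert-butyl trans-6-methyl-2,4-dioxocyclohexane-1-carbothioate F6. F6 and 17 are then joined with AgO2CCF3 in THF at room temperature, a known silver-promoted conversion of β-keto thioesters into β-keto esters, to give 19.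

**Further compounds**

F1 | step 15 | methyl 5-(benzyloxy)-6-bromo-7-formyl-2,2-dimethyl-4H-1,3-benzodioxine-8-carboxylate | COC(=O)c1c(C=O)c(Br)c(OCc2ccccc2)c2COC(C)(C)Oc12
F2 | step 15 | methyl 5-(benzyloxy)-6-bromo-7-(1,3-dioxolan-2-yl)-2,2-dimethyl-4H-1,3-benzodioxine-8-carboxylate | COC(=O)c1c(C2OCCO2)c(Br)c(OCc2ccccc2)c2COC(C)(C)Oc12
F3 | step 15 | methyl 6-bromo-7-(1,3-dioxolan-2-yl)-5-hydroxy-2,2-dimethyl-4H-1,3-benzodioxine-8-carboxylate | COC(=O)c1c(C2OCCO2)c(Br)c(O)c2COC(C)(C)Oc12
F4 | step 15 | 6-bromo-7-(1,3-dioxolan-2-yl)-8-(methoxycarbonyl)-2,2-dimethyl-4H-1,3-benzodioxin-5-yl trans-6-methyl-2,4-dioxocyclohexane-1-carboxylate (racemate, one enantiomer drawn) | C[C@@H]1CC(=O)CC(=O)[C@H]1C(=O)Oc1c(Br)c(C2OCCO2)c(C(=O)OC)c2OC(C)(C)OCc12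
F0 | step 21 | none | none
F5 | step 13 | S-tert-butyl 3-oxobutanethioate | CC(=O)CC(=O)SC(C)(C)C
F6 | step 13 | S-tert-butyl trans-6-methyl-2,4-dioxocyclohexane-1-carbothioate (racemate, one enantiomer drawn) | C[C@@H]1CC(=O)CC(=O)[C@H]1C(=O)SC(C)(C)C
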